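## Retrosynthetic overview

1. The target comes from its tri-O-benzyl ether by one hydrogenolysis. Nothing else changes once ring C exists.
2. Ring C is cut at C3–C4. C4 becomes a formyl group on C4a of ring A, and C2–C3 becomes the C=CH2 of a 1-arylvinyl ether on O1. An enantioselective Rh-catalysed intramolecular alkene hydroacylation then closes ring C, makes the C4 ketone at its final oxidation level and sets C2, all in one isomerisation of a flat precursor.
3. Enabling feature: C2 carries both O1 and ring B, and C3 is a bare CH2 next to the C4 carbonyl, which sits on C4a ortho to C8a–O1. C2 can therefore be flattened to an enol-ether carbon without allylic hydrogen, with its =CH2 end within reach of the formyl C–H. In ring A, C6 lies para to C8a–O1 and between the equivalent C5–O and C7–O, so formylation at either free position gives the same aldehyde.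
4. The enol ether comes from Mitsunobu etherification of the O1 phenol with a bromohydrin, followed by dehydrobromination. The aldehyde comes from a Vilsmeier–Haack formylation.
5. The piperidine comes from the tert-butanesulfinyl aldimine of protected 2,4,6-trihydroxybenzaldehyde, a 4-chlorobutyl Grignard reagent and an N-alkylation. Ring order: rings A and B are bought, the piperidine ring closes in step 5, and ring C closes in step 12.

Key step: step 12

The enantiomer of DTBM-SEGPHOS that opens the enol-ether face giving 2S is used in step 12; both antipodes are sold, the two possible products are diastereomers, so the sense can be read on the first run.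

## Route

Step 1
Reactants: 1 2,4,6-trihydroxybenzaldehyde
Product: 2 4-(allyloxy)-2,6-dihydroxybenzaldehyde
Conditions: allyl bromide (1.0 equiv), K2CO3 (1.0 equiv), DMF, 0 °C to rt
Reagents that add atoms: allyl bromide, C=CCBr
Why: Williamson etherification, in which the 4-OH is the most acidic hydroxyl and the only one never tied into the hydrogen bond to the formyl oxygen, so one equivalent of base and halide should alkylate it first.

Step 2
Reactants: 2 4-(allyloxy)-2,6-dihydroxybenzaldehyde
Product: 3 4-(allyloxy)-2,6-bis(benzyloxy)benzaldehyde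
Conditions: BnBr (2.5 equiv), K2CO3, DMF, 60 °C
Reagents that add atoms: benzyl bromide, BrCc1ccccc1
Why: Williamson etherification under more forcing conditions benzylates both chelated ortho hydroxyls, and the allyl ether is inert.

Step 3
Reactants: 3 4-(allyloxy)-2,6-bis(benzyloxy)benzaldehyde; 4 (R)-2-methylpropane-2-sulfinamide
Product: 5 (R)-N-{(E)-[4-(allyloxy)-2,6-bis(benzyloxy)phenyl]methylidene}-2-methylpropane-2-sulfinamide
Conditions: Ti(OEt)4, THF, 60 °C
Reagents that add atoms: none
Why: Ti(OEt)4-mediated condensation of an aldehyde with tert-butanesulfinamide gives the E aldimine and leaves the sulfur configuration untouched.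

Step 4
Reactants: 5 (R)-N-{(E)-[4-(allyloxy)-2,6-bis(benzyloxy)phenyl]methylidene}-2-methylpropane-2-sulfinamide
Product: 6 (R)-N-{(1S)-1-[4-(allyloxy)-2,6-bis(benzyloxy)phenyl]-5-chloropentyl}-2-methylpropane-2-sulfinamide
Conditions: Cl(CH2)4MgBr (from Br(CH2)4Cl and Mg, Et2O), CH2Cl2, −48 °C to rt; then H2O
Reagents that add atoms: 4-chlorobutylmagnesium bromide, ClCCCC[Mg]Br
Why: 1,2-addition of a Grignard reagent to an N-tert-butanesulfinyl aldimine in a non-coordinating solvent, where a six-membered chair transition state (Mg on the sulfinyl oxygen, tert-butyl and aryl equatorial) delivers the alkyl group to one imine face and sets the (S) carbon from the (R) sulfur, and the minor diastereomer can be removed by chromatography.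

Step 5
Reactants: 6 (R)-N-{(1S)-1-[4-(allyloxy)-2,6-bis(benzyloxy)phenyl]-5-chloropentyl}-2-methylpropane-2-sulfinamide
Product: 7 (2S)-2-[4-(allyloxy)-2,6-bis(benzyloxy)phenyl]-1-[(R)-tert-butylsulfinyl]piperidine
Conditions: KN(SiMe3)2, THF, 0 °C to rt
Reagents that add atoms: none
Why: Intramolecular SN2 N-alkylation (6-exo-tet) of the sulfinamide anion closes the piperidine ring without involving the stereocentre.

Step 6
Reactants: 7 (2S)-2-[4-(allyloxy)-2,6-bis(benzyloxy)phenyl]-1-[(R)-tert-butylsulfinyl]piperidine
Product: 9 (2S)-2-[4-(allyloxy)-2,6-bis(benzyloxy)phenyl]-1-methylpiperidine, via piperidinium chloride 8 (not isolated)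
Conditions: HCl (4 M in dioxane), MeOH, 0 °C, evaporate; then aq. CH2O, NaOAc, NaBH(OAc)3, ClCH2CH2Cl, rt
Reagents that add atoms: formaldehyde, C=O
Why: Acid methanolysis of the S–N bond followed by reductive amination with formaldehyde, where the short cold acid contact keeps the donor-rich benzylic C–N bond from ionising and the fully etherified ring A does not compete for the iminium ion.

Step 7
Reactants: 9 (2S)-2-[4-(allyloxy)-2,6-bis(benzyloxy)phenyl]-1-methylpiperidine
Product: 11 6-(allyloxy)-2,4-bis(benzyloxy)-3-[(2S)-1-methylpiperidin-2-yl]benzaldehyde, via iminium chloride 10 (not isolated)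
Conditions: POCl3, DMF, 0 °C to rt; then H2O
Reagents that add atoms: N,N-dimethylformamide, CN(C)C=O; water, O
Why: Vilsmeier–Haack formylation of a phloroglucinol triether, in which the two free positions of ring A are interchanged by rotation about the aryl–piperidine bond, so only one aldehyde can form and it lies ortho to the oxygen that becomes O1.

Step 8
Reactants: 11 6-(allyloxy)-2,4-bis(benzyloxy)-3-[(2S)-1-methylpiperidin-2-yl]benzaldehyde
Product: 12 2,4-bis(benzyloxy)-6-hydroxy-3-[(2S)-1-methylpiperidin-2-yl]benzaldehyde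
Conditions: Pd(PPh3)4 (cat.), morpholine, THF, rt
Reagents that add atoms: none
Why: Tsuji–Trost-type deallylation, in which zerovalent palladium ionises the aryl allyl ether and morpholine takes up the allyl group while benzyl ethers, aldehyde and amine are left alone, and the phenol is freed only after the formyl group has made ring A too electron-poor for quinone-methide-type loss of the benzylic amine.

Step 9
Reactants: 13 1-[4-(benzyloxy)phenyl]-2-bromoethan-1-one
Product: 14 racemic 1-[4-(benzyloxy)phenyl]-2-bromoethan-1-ol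
Conditions: NaBH4, MeOH, 0 °C
Reagents that add atoms: none
Why: Borohydride reduction of an alpha-bromo ketone stops at the bromohydrin in the cold, and the racemate suffices because this centre is erased in step 11.

Step 10
Reactants: 12 2,4-bis(benzyloxy)-6-hydroxy-3-[(2S)-1-methylpiperidin-2-yl]benzaldehyde; 14 racemic 1-[4-(benzyloxy)phenyl]-2-bromoethan-1-ol
Product: 15 2,4-bis(benzyloxy)-6-{1-[4-(benzyloxy)phenyl]-2-bromoethoxy}-3-[(2S)-1-methylpiperidin-2-yl]benzaldehyde (both epimers at the ether carbon)
Conditions: PPh3, DIAD, THF, 0 °C to rt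
Reagents that add atoms: none
Why: Mitsunobu etherification of an acidic salicylaldehyde-type phenol with a secondary benzylic alcohol, where the configuration of the new ether carbon is irrelevant because step 11 erases it.

Step 11
Reactants: 15 2,4-bis(benzyloxy)-6-{1-[4-(benzyloxy)phenyl]-2-bromoethoxy}-3-[(2S)-1-methylpiperidin-2-yl]benzaldehyde
Product: 16 2,4-bis(benzyloxy)-6-({1-[4-(benzyloxy)phenyl]ethenyl}oxy)-3-[(2S)-1-methylpiperidin-2-yl]benzaldehyde
Conditions: KOtBu, THF, 0 °C
Reagents that add atoms: none
Why: E2 dehydrobromination of a beta-bromo ether, the classical route to alpha-alkoxystyrenes, in which the benzylic oxygen-bearing C–H is lost together with bromide (a far better leaving group than the aryloxide) and the aldehyde has no alpha-hydrogen.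

Step 12
Reactants: 16 2,4-bis(benzyloxy)-6-({1-[4-(benzyloxy)phenyl]ethenyl}oxy)-3-[(2S)-1-methylpiperidin-2-yl]benzaldehyde
Product: 19 (2S)-5,7-bis(benzyloxy)-2-[4-(benzyloxy)phenyl]-6-[(2S)-1-methylpiperidin-2-yl]-2,3-dihydro-4H-chromen-4-one, via ammonium tetrafluoroborate 17 (not isolated), via flavanone ammonium tetrafluoroborate 18 (not isolated)
Conditions: HBF4·OEt2 (1.0 equiv), CH2Cl2, −78 °C, evaporate; [Rh(cod)2]BF4 and DTBM-SEGPHOS (5 mol % each, ligand used as whichever enantiomer delivers 2S, cod removed with H2 beforehand), ClCH2CH2Cl, 4 Å sieves, 60 °C; aq. NaHCO3 on work-up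
Reagents that add atoms: none
Why: Proposed new method: the cationic monovalent rhodium bisphosphine complex binds the enol-ether alkene of 17 and adds oxidatively into the neighbouring formyl C–H bond, the hydride of the resulting trivalent acyl rhodium hydride migrates to the inner alkene carbon (C2) to leave a primary alkyl at C3 within a seven-membered rhodacycle, and C–C reductive elimination joins C3 to C4. The closest known reaction type is the enantioselective rhodium-bisphosphine intramolecular hydroacylation of 1,1-disubstituted alkenes, as in 2-(2-substituted allyl)benzaldehydes giving 3-substituted tetralones and alpha-substituted 2-vinylbenzaldehydes giving 3-substituted indanones; what is new is oxygen in place of the benzylic CH2, that is an aryl 1-arylvinyl ether as the alkene. Ring C closes in the 6-endo-trig mode, both alkene carbons ending inside the ring. C2 is the only new stereocentre and is fixed in the hydride migration by the alkene face that the chiral pocket of the ligand allows to bind (catalyst control; the piperidine centre is too remote to interfere), and any 2R epimer is a diastereomer that chromatography or crystallisation can remove. The step needs closure at the CH2 terminus and not at C2, and the substrate secures this because C2 is fully substituted, so the alternative would need a tertiary alkyl rhodium and a reductive elimination to a quaternary carbon; the alkene has no allylic hydrogen and cannot isomerise, O1 lies inside the rhodacycle where the syn-coplanar geometry for beta-aryloxy elimination is out of reach, and the donor-rich aryl group slows decarbonylation. The basic nitrogen is masked as its ammonium tetrafluoroborate, too weak an acid to protonate the enol ether under anhydrous conditions, so that it neither binds rhodium nor deprotonates the rhodium hydride.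

Step 13
Reactants: 19 (2S)-5,7-bis(benzyloxy)-2-[4-(benzyloxy)phenyl]-6-[(2S)-1-methylpiperidin-2-yl]-2,3-dihydro-4H-chromen-4-one
Product: 20 (2S)-5,7-dihydroxy-2-(4-hydroxyphenyl)-6-[(2S)-1-methylpiperidin-2-yl]-2,3-dihydro-4H-chromen-4-one
Conditions: H2 (1 atm), Pd/C, EtOAc–MeOH, rt, stopped after uptake of three equivalents
Reagents that add atoms: none
Why: Hydrogenolysis of aryl benzyl ethers over Pd/C should outrun cleavage of the cyclic benzylic C2–O1 and C–N bonds, and the neutral base-free medium avoids retro-oxa-Michael opening, so both stereocentres are kept.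

## Compound list

1 | 2,4,6-trihydroxybenzaldehyde | O=Cc1c(O)cc(O)cc1O | starting material
2 | 4-(allyloxy)-2,6-dihydroxybenzaldehyde | C=CCOc1cc(O)c(C=O)c(O)c1 | intermediate
3 | 4-(allyloxy)-2,6-bis(benzyloxy)benzaldehyde | C=CCOc1cc(OCc2ccccc2)c(C=O)c(OCc2ccccc2)c1 | intermediate
4 | (R)-2-methylpropane-2-sulfinamide | CC(C)(C)[S@@](=O)N | starting material
5 | (R)-N-{(E)-[4-(allyloxy)-2,6-bis(benzyloxy)phenyl]methylidene}-2-methylpropane-2-sulfinamide | CC(C)(C)[S@@](=O)/N=C/c1c(OCc2ccccc2)cc(OCC=C)cc1OCc1ccccc1 | intermediate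
6 | (R)-N-{(1S)-1-[4-(allyloxy)-2,6-bis(benzyloxy)phenyl]-5-chloropentyl}-2-methylpropane-2-sulfinamide | CC(C)(C)[S@@](=O)N[C@@H](CCCCCl)c1c(OCc2ccccc2)cc(OCC=C)cc1OCc1ccccc1 | intermediate
7 | (2S)-2-[4-(allyloxy)-2,6-bis(benzyloxy)phenyl]-1-[(R)-tert-butylsulfinyl]piperidine | CC(C)(C)[S@@](=O)N1CCCC[C@H]1c1c(OCc2ccccc2)cc(OCC=C)cc1OCc1ccccc1 | intermediate
8 | (2S)-2-[4-(allyloxy)-2,6-bis(benzyloxy)phenyl]piperidinium chloride (not isolated) | [Cl-].[NH2+]1CCCC[C@H]1c1c(OCc2ccccc2)cc(OCC=C)cc1OCc1ccccc1 | intermediate
9 | (2S)-2-[4-(allyloxy)-2,6-bis(benzyloxy)phenyl]-1-methylpiperidine | CN1CCCC[C@H]1c1c(OCc2ccccc2)cc(OCC=C)cc1OCc1ccccc1 | intermediate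
10 | N-({6-(allyloxy)-2,4-bis(benzyloxy)-3-[(2S)-1-methylpiperidin-2-yl]phenyl}methylidene)-N-methylmethanaminium chloride (not isolated) | [Cl-].CN1CCCC[C@H]1c1c(OCc2ccccc2)cc(OCC=C)c(C=[N+](C)C)c1OCc1ccccc1 | intermediate
11 | 6-(allyloxy)-2,4-bis(benzyloxy)-3-[(2S)-1-methylpiperidin-2-yl]benzaldehyde | CN1CCCC[C@H]1c1c(OCc2ccccc2)cc(OCC=C)c(C=O)c1OCc1ccccc1 | intermediate
12 | 2,4-bis(benzyloxy)-6-hydroxy-3-[(2S)-1-methylpiperidin-2-yl]benzaldehyde | CN1CCCC[C@H]1c1c(OCc2ccccc2)cc(O)c(C=O)c1OCc1ccccc1 | intermediate
13 | 1-[4-(benzyloxy)phenyl]-2-bromoethan-1-one | O=C(CBr)c1ccc(OCc2ccccc2)cc1 | starting material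
14 | racemic 1-[4-(benzyloxy)phenyl]-2-bromoethan-1-ol | OC(CBr)c1ccc(OCc2ccccc2)cc1 | intermediate
15 | 2,4-bis(benzyloxy)-6-{1-[4-(benzyloxy)phenyl]-2-bromoethoxy}-3-[(2S)-1-methylpiperidin-2-yl]benzaldehyde (both epimers at the ether carbon) | CN1CCCC[C@H]1c1c(OCc2ccccc2)cc(OC(CBr)c2ccc(OCc3ccccc3)cc2)c(C=O)c1OCc1ccccc1 | intermediate
16 | 2,4-bis(benzyloxy)-6-({1-[4-(benzyloxy)phenyl]ethenyl}oxy)-3-[(2S)-1-methylpiperidin-2-yl]benzaldehyde | CN1CCCC[C@H]1c1c(OCc2ccccc2)cc(OC(=C)c2ccc(OCc3ccccc3)cc2)c(C=O)c1OCc1ccccc1 | intermediate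
17 | N-protonated 16 as tetrafluoroborate (not isolated) | F[B-](F)(F)F.C[NH+]1CCCC[C@H]1c1c(OCc2ccccc2)cc(OC(=C)c2ccc(OCc3ccccc3)cc2)c(C=O)c1OCc1ccccc1 | intermediate
18 | N-protonated 19 as tetrafluoroborate (not isolated) | F[B-](F)(F)F.C[NH+]1CCCC[C@H]1c1c(OCc2ccccc2)cc2c(c1OCc1ccccc1)C(=O)C[C@@H](c1ccc(OCc3ccccc3)cc1)O2 | intermediate
19 | (2S)-5,7-bis(benzyloxy)-2-[4-(benzyloxy)phenyl]-6-[(2S)-1-methylpiperidin-2-yl]-2,3-dihydro-4H-chromen-4-one | CN1CCCC[C@H]1c1c(OCc2ccccc2)cc2c(c1OCc1ccccc1)C(=O)C[C@@H](c1ccc(OCc3ccccc3)cc1)O2 | intermediate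
20 | (2S)-5,7-dihydroxy-2-(4-hydroxyphenyl)-6-[(2S)-1-methylpiperidin-2-yl]-2,3-dihydro-4H-chromen-4-one | CN1CCCC[C@H]1c1c(O)cc2c(c1O)C(=O)C[C@@H](c1ccc(O)cc1)O2 | target

## Step count and risks

Total step count: 13.
Longest linear sequence: 12 steps (steps 1–8 and 10–13, from 1).

**1. Step 12 (new method).**
- What may go wrong:
  - hydride migration to the CH2 terminus followed by closure at the inner carbon;
  - loss of CO from the acyl rhodium hydride;
  - aldol-type attack of the enol ether on the formyl group, triggered by acid or by the Lewis-acidic metal;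
  - hydrolysis of the enol ether by traces of water;
  - weak facial selectivity.
- Fallback (known chemistry, same bond): it sets out from 12 and 13 and comes back at 19. Corey–Bakshi–Shibata reduction of 13 ((S)-Me-CBS oxazaborolidine, BH3·SMe2) gives (1S)-1-[4-(benzyloxy)phenyl]-2-bromoethan-1-ol F1. Mitsunobu etherification of 12 with F1 goes with inversion. It gives 2,4-bis(benzyloxy)-6-{(1R)-1-[4-(benzyloxy)phenyl]-2-bromoethoxy}-3-[(2S)-1-methylpiperidin-2-yl]benzaldehyde F2, which already holds the C2 configuration. An N-heterocyclic carbene (thiazolium or triazolium salt, DBU, toluene) then turns the formyl group into an acyl anion equivalent that displaces the primary bromide (6-exo-tet). This reaction type is known for 2-(2-haloethoxy)benzaldehydes giving chroman-4-ones. It forms C3–C4 without touching C2 and gives 19.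

**2. Step 10.**
- What may go wrong:
  - ionisation of the activated, donor-substituted benzylic alcohol, with elimination or capture by the hydrazide;
  - sluggish reaction of the hydrogen-bonded phenol;
  - in the next step, competing loss of the aryloxide.
- Fallback: it sets out from 9 and comes back at 16, building the enol ether from an ester before the aldehyde exists. Compound 9 is deallylated as in step 8 to 3,5-bis(benzyloxy)-4-[(2S)-1-methylpiperidin-2-yl]phenol F3. Bromination ortho to the hydroxyl (NBS, CH2Cl2, −78 °C) gives 3,5-bis(benzyloxy)-2-bromo-4-[(2S)-1-methylpiperidin-2-yl]phenol F4. Acylation with 4-(benzyloxy)benzoyl chloride (Et3N, DMAP) gives the aryl 4-(benzyloxy)benzoate F5. Petasis methylenation of the ester carbonyl (Cp2TiMe2, toluene, 70 °C), known for aryl benzoates, gives the bromo enol ether F6. Bromine–lithium exchange (n-BuLi, THF, −78 °C) gives the aryllithium F7, which is quenched with DMF to give 16.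

**3. Step 4.**
- What may go wrong:
  - poor facial selectivity, because the ortho benzyloxy oxygens compete with the sulfinyl oxygen for magnesium;
  - slow addition to the donor-rich imine, with competing beta-hydride reduction.
- Fallback: it sets out from 3 and comes back at 9, giving up auxiliary control for a short racemic sequence and a separation. The same Grignard reagent is added to aldehyde 3 itself to give racemic 1-[4-(allyloxy)-2,6-bis(benzyloxy)phenyl]-5-chloropentan-1-ol F8. Excess methylamine (NaI, EtOH, 50 °C) displaces the primary chloride to give racemic 1-[4-(allyloxy)-2,6-bis(benzyloxy)phenyl]-5-(methylamino)pentan-1-ol F9. Cyclodehydration (SOCl2, then aq. NaOH), helped by the easily ionised benzylic position, gives racemic 2-[4-(allyloxy)-2,6-bis(benzyloxy)phenyl]-1-methylpiperidine F10. Preparative chromatography on a chiral stationary phase then gives 9.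

## Further compounds

F1 | step 12 | (1S)-1-[4-(benzyloxy)phenyl]-2-bromoethan-1-ol | O[C@H](CBr)c1ccc(OCc2ccccc2)cc1
F2 | step 12 | 2,4-bis(benzyloxy)-6-{(1R)-1-[4-(benzyloxy)phenyl]-2-bromoethoxy}-3-[(2S)-1-methylpiperidin-2-yl]benzaldehyde | CN1CCCC[C@H]1c1c(OCc2ccccc2)cc(O[C@@H](CBr)c2ccc(OCc3ccccc3)cc2)c(C=O)c1OCc1ccccc1
F3 | step 10 | 3,5-bis(benzyloxy)-4-[(2S)-1-methylpiperidin-2-yl]phenol | CN1CCCC[C@H]1c1c(OCc2ccccc2)cc(O)cc1OCc1ccccc1
F4 | step 10 | 3,5-bis(benzyloxy)-2-bromo-4-[(2S)-1-methylpiperidin-2-yl]phenol | CN1CCCC[C@H]1c1c(OCc2ccccc2)cc(O)c(Br)c1OCc1ccccc1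
F5 | step 10 | 3,5-bis(benzyloxy)-2-bromo-4-[(2S)-1-methylpiperidin-2-yl]phenyl 4-(benzyloxy)benzoate | CN1CCCC[C@H]1c1c(OCc2ccccc2)cc(OC(=O)c2ccc(OCc3ccccc3)cc2)c(Br)c1OCc1ccccc1
F6 | step 10 | (2S)-2-[2,6-bis(benzyloxy)-4-({1-[4-(benzyloxy)phenyl]ethenyl}oxy)-3-bromophenyl]-1-methylpiperidine | CN1CCCC[C@H]1c1c(OCc2ccccc2)cc(OC(=C)c2ccc(OCc3ccccc3)cc2)c(Br)c1OCc1ccccc1
F7 | step 10 | aryllithium from F6 (lithium in place of bromine) | CN1CCCC[C@H]1c1c(OCc2ccccc2)cc(OC(=C)c2ccc(OCc3ccccc3)cc2)c([Li])c1OCc1ccccc1
F8 | step 4 | racemic 1-[4-(allyloxy)-2,6-bis(benzyloxy)phenyl]-5-chloropentan-1-ol | OC(CCCCCl)c1c(OCc2ccccc2)cc(OCC=C)cc1OCc1ccccc1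
F9 | step 4 | racemic 1-[4-(allyloxy)-2,6-bis(benzyloxy)phenyl]-5-(methylamino)pentan-1-ol | CNCCCCC(O)c1c(OCc2ccccc2)cc(OCC=C)cc1OCc1ccccc1
F10 | step 4 | racemic 2-[4-(allyloxy)-2,6-bis(benzyloxy)phenyl]-1-methylpiperidine | CN1CCCCC1c1c(OCc2ccccc2)cc(OCC=C)cc1OCc1ccccc1
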